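**Retrosynthetic overview**

1. Target ⇐ allylic oxidation, hydroboration and methylenation of a seven-membered allylic lactone 32; that lactone carries both the C1 enal carbon (locked Z) and the start of the hydroxypropyl arm.
2. 32 ⇐ B-alkyl Suzuki coupling of the core vinyl lactone 14 with the oxolane vinyl iodide 30.
3. 14 ⇐ key step: ring-expanding Claisen ([3,3]) rearrangement of a cyclic ketene acetal. It forms the C5–C6 bond, sets C6 and fixes the tetrasubstituted alkene; C11 and C10 then follow from C6.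
4. The Claisen precursor comes from (S)-lactic acid (Seebach dioxolanone aldol onto cyclohexane-1,4-dione). 30 comes from (R)-malic acid (chelation-controlled Grignard addition, oxocarbenium alkynylation, carboalumination).
5. Ring order: cyclohexane bought; seven-membered lactone made in the Claisen step and opened at the end; oxolane ring made by lactonisation in fragment B before the coupling.

Assumption: locants follow iridal numbering (C1 = CHO carbon, C2 = its alkene carbon, C3–C5 = hydroxypropyl arm, C6–C11 = cyclohexane, C12–C15 = linker, C16–C19 = oxolane carbons); (S)-lactic acid and (R)-malic acid are the purchased sources of chirality.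

**Fragment A (core)**

Step 1
Reactants: 1 (S)-lactic acid; 2 pivalaldehyde
Product: 3 (2S,5S)-2-tert-butyl-5-methyl-1,3-dioxolan-4-one
Conditions: p-TsOH·H2O (cat.), H2SO4 (cat.), pentane, reflux, Dean–Stark; recrystallise from Et2O/pentane at −78 °C
Reagents that add atoms: none
Why: Acid-catalysed acetalisation (Seebach self-regeneration of stereocentres); the lactic acid centre induces the cis acetal centre, which is enriched by crystallisation.

Step 2
Reactants: 3 cis-dioxolanone; 4 cyclohexane-1,4-dione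
Product: 5 (2S,5R)-2-tert-butyl-5-(1-hydroxy-4-oxocyclohexyl)-5-methyl-1,3-dioxolan-4-one
Conditions: LDA, THF, −78 °C; enolate added to 4 (3 equiv), THF, −78 °C; AcOH quench at −78 °C
Reagents that add atoms: none
Why: Seebach aldol addition; the enolate is attacked trans to the tert-butyl group, so the ring replaces the lactic acid hydrogen with retention and gives the quaternary (R)-centre (C2), while excess symmetric dione limits double addition.

Step 3
Reactants: 5 aldol adduct
Product: 6 (2S,5R)-2-tert-butyl-5-methyl-5-(4-oxocyclohex-1-en-1-yl)-1,3-dioxolan-4-one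
Conditions: Martin sulfurane, CH2Cl2, 0 °C to rt
Reagents that add atoms: none
Why: Martin sulfurane dehydration of the tertiary alcohol; C2 has no hydrogen and the ring is symmetric, so only one β,γ-unsaturated ketone can form.

Step 4
Reactants: 6 β,γ-enone
Product: 8 (2S,5R)-2-tert-butyl-5-[4-(tert-butyldimethylsilyloxy)-3-methylcyclohexa-1,3-dien-1-yl]-5-methyl-1,3-dioxolan-4-one, via methylated enone 7 (not isolated)
Conditions: LDA (1.05 equiv), THF, −78 °C; MeI; then Et3N, TBSOTf, −78 to 0 °C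
Reagents that add atoms: iodomethane, CI; tert-butyldimethylsilyl trifluoromethanesulfonate, CC(C)(C)[Si](C)(C)OS(=O)(=O)C(F)(F)F
Why: The doubly activated CH2 between carbonyl and alkene is deprotonated and the dienolate is methylated at its α-carbon (C11), then soft enolisation gives the conjugated silyl dienol ether; the transient C11 centre (epimer mixture) becomes sp2 again.

Step 5
Reactants: 8 silyl dienol ether dioxolanone
Product: 9 (2R)-2-[4-(tert-butyldimethylsilyloxy)-3-methylcyclohexa-1,3-dien-1-yl]propane-1,2-diol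
Conditions: LiAlH4, Et2O, 0 °C; NaOH/H2O work-up
Reagents that add atoms: none
Why: Hydride reduction of the acylal carbonyl releases the 1,2-diol and neopentyl alcohol; the silyl enol ether is inert to hydride and the C2 centre is untouched.

Step 6
Reactants: 9 diol
Product: 10 (4R)-4-[4-(tert-butyldimethylsilyloxy)-3-methylcyclohexa-1,3-dien-1-yl]-4-methyl-1,3-dioxolan-2-one
Conditions: CDI, DMAP (cat.), CH2Cl2, rt
Reagents that add atoms: 1,1'-carbonyldiimidazole, O=C(n1ccnc1)n1ccnc1
Why: Carbonylation of the primary alcohol and five-membered ring closure onto the tertiary alcohol under neutral conditions that spare the acid-labile dienol ether.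

Step 7
Reactants: 10 cyclic carbonate
Product: 12 (9aR)-8-(tert-butyldimethylsilyloxy)-5,9-dimethyl-4,6,7,9a-tetrahydro-3-benzoxepin-2(1H)-one, via ketene acetal 11 (not isolated)
Conditions: Cp2TiMe2 (2 equiv), toluene, 105 °C, dark
Reagents that add atoms: Cp2TiMe2, C[Ti](C)(C1C=CC=C1)C1C=CC=C1
Why: Petasis methylenation of the carbonate followed by a ring-expanding Claisen [3,3] rearrangement; C5 arrives at C6 on the face from which the C2–O bond leaves, so (R)-C2 gives (R)-C6, and because C1 and C6 sit in one seven-membered ring the new tetrasubstituted C2=C7 alkene can only be Z.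

Step 8
Reactants: 12 bicyclic silyl enol ether lactone
Product: 13 (9S,9aR)-9-ethenyl-5,9-dimethyl-4,6,7,9a-tetrahydro-3-benzoxepine-2,8(1H,9H)-dione
Conditions: vinyl bromide, Pd2(dba)3 (cat.), P(t-Bu)3 (cat.), Bu3SnF, toluene, 80 °C, sealed tube
Reagents that add atoms: vinyl bromide, C=CBr
Why: Kuwajima–Urabe-type palladium-catalysed α-vinylation of the regiodefined tin enolate; the vinyl group enters C11 anti to the pseudo-axial C5 branch on C6, giving the quaternary centre with methyl cis to that branch.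

Step 9
Reactants: 13 vinyl keto lactone
Product: 14 (8S,9S,9aR)-9-ethenyl-8-hydroxy-5,8,9-trimethyl-1,4,6,7,8,9a-hexahydro-3-benzoxepin-2(9H)-one
Conditions: MeMgBr, CeCl3, THF, −78 °C; AcOH quench at −78 °C
Reagents that add atoms: methylmagnesium bromide, C[Mg]Br
Why: Imamoto organocerium 1,2-addition, faster at the ketone than at the lactone at −78 °C; equatorial attack anti to the syn-axial C5 branch puts the C10 hydroxyl cis to that branch.

**Fragment B (oxolane)**

Step 10
Reactants: 15 (R)-malic acid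
Product: 18 (3R)-3-hydroxy-4-[methoxy(methyl)amino]-4-oxobutanoic acid, via trifluoroacetyl anhydride 16 (not isolated), via trifluoroacetate amide 17 (not isolated)
Conditions: (CF3CO)2O, 0 °C to rt; evaporate; MeNH(OMe)·HCl, pyridine, CH2Cl2, 0 °C; then MeOH
Reagents that add atoms: trifluoroacetic anhydride, O=C(OC(=O)C(F)(F)F)C(F)(F)F (atoms in 16 and 17 only); N,O-dimethylhydroxylamine hydrochloride, CNOC.Cl
Why: Regioselective anhydride opening at the carbonyl next to the electron-poor acyloxy group gives the Weinreb amide at C19, and methanol removes the trifluoroacetate; the purchased centre (C18) is not touched.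

Step 11
Reactants: 18 Weinreb amide acid; 19 5-bromo-2-methylpent-2-ene
Product: 21 (3R)-3-hydroxy-8-methyl-4-oxonon-7-enoic acid, via Grignard reagent 20 (not isolated)
Conditions: 19, Mg, THF (gives 20, 3.5 equiv); 18 added at 0 °C, then rt; aqueous citric acid
Reagents that add atoms: magnesium, [Mg] (atoms in 20 only)
Why: Weinreb ketone synthesis; two equivalents of Grignard reagent deprotonate OH and CO2H, the third adds once to the amide, and the chelated adduct collapses to the ketone only on work-up.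

Step 12
Reactants: 21 hydroxy keto acid
Product: 23 (4R,5S)-4-hydroxy-5-methyl-5-(4-methylpent-3-en-1-yl)oxolan-2-one, via dihydroxy acid 22 (not isolated)
Conditions: MeMgBr (4 equiv), THF, −78 to −20 °C; aqueous NH4Cl; then PPTS (cat.), CH2Cl2, rt
Reagents that add atoms: methylmagnesium bromide, C[Mg]Br
Why: Cram chelation-controlled Grignard addition; magnesium bridges the α-alkoxide and the ketone and methyl attacks from the hydrogen side of C18, setting (S)-C19, and the γ-hydroxy acid then lactonises.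

Step 13
Reactants: 23 hydroxy lactone
Product: 24 (4R,5S)-4-(tert-butyldimethylsilyloxy)-5-methyl-5-(4-methylpent-3-en-1-yl)oxolan-2-one
Conditions: TBSOTf, 2,6-lutidine, CH2Cl2, −78 to 0 °C
Reagents that add atoms: tert-butyldimethylsilyl trifluoromethanesulfonate, CC(C)(C)[Si](C)(C)OS(=O)(=O)C(F)(F)F
Why: Silylation under a weak, hindered base that does not trigger β-elimination to the butenolide; an ether at C18 is needed for the next stereocontrol.

Step 14
Reactants: 24 silyloxy lactone
Product: 26 (4R,5S)-4-(tert-butyldimethylsilyloxy)-5-methyl-5-(4-methylpent-3-en-1-yl)oxolan-2-yl acetate, via aluminium lactolate 25 (not isolated)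
Conditions: i-Bu2AlH, CH2Cl2, −78 °C; then pyridine, DMAP, Ac2O, −78 to 0 °C
Reagents that add atoms: i-Bu2AlH, CC(C)C[AlH]CC(C)C (atoms in 25 only); acetic anhydride, CC(=O)OC(C)=O
Why: Rychnovsky reductive acetylation; the tetrahedral aluminium hemiacetal is trapped as the anomeric acetate (anomer mixture, which converges in the next step).

Step 15
Reactants: 26 lactol acetate
Product: 28 (2S,3R,5R)-5-ethynyl-2-methyl-2-(4-methylpent-3-en-1-yl)oxolan-3-ol, via bis-silyl alkyne 27 (not isolated)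
Conditions: Me3SiC≡CSnBu3, BF3·OEt2, CH2Cl2, −78 °C; then TBAF (excess), THF, rt
Reagents that add atoms: trimethyl[(tributylstannyl)ethynyl]silane, C[Si](C)(C)C#C[Sn](CCCC)(CCCC)CCCC
Why: Lewis-acid C-glycosylation of the oxocarbenium ion; by the Woerpel inside-attack model the pseudo-axial C18 silyloxy group directs the alkynyl group 1,3-cis to it (sets C16), and fluoride then removes both silyl groups.

Step 16
Reactants: 28 alkynol
Product: 30 (2S,3R,5R)-5-[(1E)-1-iodoprop-1-en-2-yl]-2-methyl-2-(4-methylpent-3-en-1-yl)oxolan-3-ol, via alkenylalane 29 (not isolated)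
Conditions: AlMe3, Cp2ZrCl2, H2O (1 equiv), CH2Cl2, −20 °C to rt; then I2, THF, −30 °C
Reagents that add atoms: trimethylaluminium, C[Al](C)C; iodine, II
Why: Negishi zirconium-catalysed carboalumination adds methyl and aluminium syn across the terminal alkyne (methyl on the inner carbon), and iodinolysis with retention gives the (E)-vinyl iodide; the trisubstituted alkene is inert.

**Coupling and endgame**

Step 17
Reactants: 14 core vinyl lactone; 30 vinyl iodide
Product: 32 (8S,9S,9aR)-8-hydroxy-9-{(3E)-4-[(2R,4R,5S)-4-hydroxy-5-methyl-5-(4-methylpent-3-en-1-yl)oxolan-2-yl]pent-3-en-1-yl}-5,8,9-trimethyl-1,4,6,7,8,9a-hexahydro-3-benzoxepin-2(9H)-one, via alkylborane 31 (not isolated)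
Conditions: 9-BBN, THF, rt to 40 °C; then 30, Pd(dppf)Cl2 (cat.), AsPh3, Cs2CO3, DMF/H2O, rt
Reagents that add atoms: 9-BBN, B1C2CCCC1CCC2 (atoms in 31 only)
Why: Anti-Markovnikov hydroboration of the only monosubstituted alkene, then B-alkyl Suzuki–Miyaura coupling with retention of the (E)-alkene; the tetrasubstituted allylic lactone coordinates palladium poorly and survives at rt.

Step 18
Reactants: 32 coupled lactone
Product: 33 lactol of 32 (C4 is CH(OH) in the seven-membered ring; anomer mixture)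
Conditions: i-Bu2AlH (excess for the two OH groups), CH2Cl2, −78 °C
Reagents that add atoms: none
Why: Low-temperature i-Bu2AlH reduction stops at the lactol because the aluminium hemiacetal is stable at −78 °C; no other carbonyl is present.

Step 19
Reactants: 33 lactol
Product: 34 (2Z)-2-[(2R,3S,4S)-4-hydroxy-3-{(3E)-4-[(2R,4R,5S)-4-hydroxy-5-methyl-5-(4-methylpent-3-en-1-yl)oxolan-2-yl]pent-3-en-1-yl}-3,4-dimethyl-2-(prop-2-en-1-yl)cyclohexylidene]propan-1-ol
Conditions: Ph3PCH3Br, KOt-Bu (excess), THF, 0 °C to rt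
Reagents that add atoms: methyltriphenylphosphonium bromide, C[P+](c1ccccc1)(c1ccccc1)c1ccccc1.[Br-]
Why: Wittig methylenation of the open hydroxy-aldehyde form adds C3 and frees the C1 allylic alcohol; the Z geometry made in step 7 is kept because the alkene itself is not touched.

Step 20
Reactants: 34 triol diene
Product: 36 (2Z)-2-[(2R,3S,4S)-4-hydroxy-3-{(3E)-4-[(2R,4R,5S)-4-hydroxy-5-methyl-5-(4-methylpent-3-en-1-yl)oxolan-2-yl]pent-3-en-1-yl}-2-(3-hydroxypropyl)-3,4-dimethylcyclohexylidene]propan-1-ol, via alkylborane 35 (not isolated)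
Conditions: 9-BBN (excess for the three OH groups), THF, 0 °C to rt; then NaOH, H2O2, 0 °C
Reagents that add atoms: 9-BBN, B1C2CCCC1CCC2 (atoms in 35 only); hydrogen peroxide, OO
Why: Brown hydroboration–oxidation; 9-BBN reacts with the monosubstituted alkene far faster than with the tri- and tetrasubstituted ones and gives the primary C3 alcohol.

Step 21
Reactants: 36 tetraol
Product: 37 target, (2Z)-2-[(2R,3S,4S)-4-hydroxy-3-{(3E)-4-[(2R,4R,5S)-4-hydroxy-5-methyl-5-(4-methylpent-3-en-1-yl)oxolan-2-yl]pent-3-en-1-yl}-2-(3-hydroxypropyl)-3,4-dimethylcyclohexylidene]propanal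
Conditions: MnO2, CH2Cl2, rt
Reagents that add atoms: none
Why: MnO2 oxidises only the allylic primary alcohol to the enal and leaves the saturated primary, secondary and tertiary alcohols and the alkene geometry unchanged.

**Compound list**

1 | (S)-lactic acid | C[C@H](O)C(=O)O | starting material
2 | pivalaldehyde | CC(C)(C)C=O | starting material
3 | (2S,5S)-2-tert-butyl-5-methyl-1,3-dioxolan-4-one | C[C@@H]1O[C@H](C(C)(C)C)OC1=O | intermediate
4 | cyclohexane-1,4-dione | O=C1CCC(=O)CC1 | starting material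
5 | (2S,5R)-2-tert-butyl-5-(1-hydroxy-4-oxocyclohexyl)-5-methyl-1,3-dioxolan-4-one | C[C@]1(C2(O)CCC(=O)CC2)O[C@H](C(C)(C)C)OC1=O | intermediate
6 | (2S,5R)-2-tert-butyl-5-methyl-5-(4-oxocyclohex-1-en-1-yl)-1,3-dioxolan-4-one | C[C@]1(C2=CCC(=O)CC2)O[C@H](C(C)(C)C)OC1=O | intermediate
7 | (2S,5R)-2-tert-butyl-5-methyl-5-(3-methyl-4-oxocyclohex-1-en-1-yl)-1,3-dioxolan-4-one, both epimers at the ring methyl carbon | C[C@]1(C2=CC(C)C(=O)CC2)O[C@H](C(C)(C)C)OC1=O | intermediate
8 | (2S,5R)-2-tert-butyl-5-[4-(tert-butyldimethylsilyloxy)-3-methylcyclohexa-1,3-dien-1-yl]-5-methyl-1,3-dioxolan-4-one | C[C@]1(C2=CC(C)=C(O[Si](C)(C)C(C)(C)C)CC2)O[C@H](C(C)(C)C)OC1=O | intermediate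
9 | (2R)-2-[4-(tert-butyldimethylsilyloxy)-3-methylcyclohexa-1,3-dien-1-yl]propane-1,2-diol | C[C@](CO)(C1=CC(C)=C(O[Si](C)(C)C(C)(C)C)CC1)O | intermediate
10 | (4R)-4-[4-(tert-butyldimethylsilyloxy)-3-methylcyclohexa-1,3-dien-1-yl]-4-methyl-1,3-dioxolan-2-one | C[C@@]1(C2=CC(C)=C(O[Si](C)(C)C(C)(C)C)CC2)COC(=O)O1 | intermediate
11 | (4R)-4-[4-(tert-butyldimethylsilyloxy)-3-methylcyclohexa-1,3-dien-1-yl]-4-methyl-2-methylidene-1,3-dioxolane | C[C@@]1(C2=CC(C)=C(O[Si](C)(C)C(C)(C)C)CC2)COC(=C)O1 | intermediate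
12 | (9aR)-8-(tert-butyldimethylsilyloxy)-5,9-dimethyl-4,6,7,9a-tetrahydro-3-benzoxepin-2(1H)-one (seven-membered allylic lactone fused to the cyclohexene at C6–C7) | CC1=C(O[Si](C)(C)C(C)(C)C)CCC2=C(C)COC(=O)C[C@@H]12 | intermediate
13 | (9S,9aR)-9-ethenyl-5,9-dimethyl-4,6,7,9a-tetrahydro-3-benzoxepine-2,8(1H,9H)-dione (vinyl trans to the C5 branch) | C=C[C@@]1(C)[C@@H]2CC(=O)OCC(C)=C2CCC1=O | intermediate
14 | (8S,9S,9aR)-9-ethenyl-8-hydroxy-5,8,9-trimethyl-1,4,6,7,8,9a-hexahydro-3-benzoxepin-2(9H)-one | C=C[C@@]1(C)[C@@H]2CC(=O)OCC(C)=C2CC[C@]1(C)O | intermediate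
15 | (R)-malic acid | OC(=O)C[C@@H](O)C(=O)O | starting material
16 | (3R)-2,5-dioxooxolan-3-yl trifluoroacetate | O=C1C[C@@H](OC(=O)C(F)(F)F)C(=O)O1 | intermediate
17 | (3R)-4-[methoxy(methyl)amino]-4-oxo-3-(trifluoroacetoxy)butanoic acid | OC(=O)C[C@@H](OC(=O)C(F)(F)F)C(=O)N(C)OC | intermediate
18 | (3R)-3-hydroxy-4-[methoxy(methyl)amino]-4-oxobutanoic acid | OC(=O)C[C@@H](O)C(=O)N(C)OC | intermediate
19 | 5-bromo-2-methylpent-2-ene | CC(C)=CCCBr | starting material
20 | (4-methylpent-3-en-1-yl)magnesium bromide | CC(C)=CCC[Mg]Br | intermediate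
21 | (3R)-3-hydroxy-8-methyl-4-oxonon-7-enoic acid | OC(=O)C[C@@H](O)C(=O)CCC=C(C)C | intermediate
22 | (3R,4S)-3,4-dihydroxy-4,8-dimethylnon-7-enoic acid | OC(=O)C[C@@H](O)[C@@](C)(O)CCC=C(C)C | intermediate
23 | (4R,5S)-4-hydroxy-5-methyl-5-(4-methylpent-3-en-1-yl)oxolan-2-one | CC(C)=CCC[C@]1(C)OC(=O)C[C@H]1O | intermediate
24 | (4R,5S)-4-(tert-butyldimethylsilyloxy)-5-methyl-5-(4-methylpent-3-en-1-yl)oxolan-2-one | CC(C)=CCC[C@]1(C)OC(=O)C[C@H]1O[Si](C)(C)C(C)(C)C | intermediate
25 | diisobutylaluminium lactolate of 24 (anomer mixture) | CC(C)=CCC[C@]1(C)OC(O[Al](CC(C)C)CC(C)C)C[C@H]1O[Si](C)(C)C(C)(C)C | intermediate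
26 | (4R,5S)-4-(tert-butyldimethylsilyloxy)-5-methyl-5-(4-methylpent-3-en-1-yl)oxolan-2-yl acetate (anomer mixture) | CC(C)=CCC[C@]1(C)OC(OC(C)=O)C[C@H]1O[Si](C)(C)C(C)(C)C | intermediate
27 | tert-butyldimethyl{[(2S,3R,5R)-2-methyl-2-(4-methylpent-3-en-1-yl)-5-[(trimethylsilyl)ethynyl]oxolan-3-yl]oxy}silane | CC(C)=CCC[C@]1(C)O[C@@H](C#C[Si](C)(C)C)C[C@H]1O[Si](C)(C)C(C)(C)C | intermediate
28 | (2S,3R,5R)-5-ethynyl-2-methyl-2-(4-methylpent-3-en-1-yl)oxolan-3-ol | CC(C)=CCC[C@]1(C)O[C@@H](C#C)C[C@H]1O | intermediate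
29 | (E)-alkenyl(dimethyl)alane from 28, hydroxyl as its dimethylaluminium alkoxide | CC(C)=CCC[C@]1(C)O[C@@H](/C(C)=C/[Al](C)C)C[C@H]1O[Al](C)C | intermediate
30 | (2S,3R,5R)-5-[(1E)-1-iodoprop-1-en-2-yl]-2-methyl-2-(4-methylpent-3-en-1-yl)oxolan-3-ol | CC(C)=CCC[C@]1(C)O[C@@H](/C(C)=C/I)C[C@H]1O | intermediate
31 | 14 with the vinyl group converted to CH2CH2–(9-borabicyclo[3.3.1]nonan-9-yl) | B1(C2CCCC1CCC2)CC[C@@]3(C)[C@@H]4CC(=O)OCC(C)=C4CC[C@]3(C)O | intermediate
32 | coupled lactone: 14 whose C11 vinyl is now the C12–C13 link to the (E)-C14=C15 alkene of the oxolane fragment | CC(C)=CCC[C@]1(C)O[C@@H](/C(C)=C/CC[C@@]2(C)[C@@H]3CC(=O)OCC(C)=C3CC[C@]2(C)O)C[C@H]1O | intermediate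
33 | lactol of 32 (anomer mixture) | CC(C)=CCC[C@]1(C)O[C@@H](/C(C)=C/CC[C@@]2(C)[C@@H]3CC(O)OCC(C)=C3CC[C@]2(C)O)C[C@H]1O | intermediate
34 | triol diene: C1 allylic alcohol, C6 allyl group, (2Z) alkene; (2Z)-2-[(2R,3S,4S)-4-hydroxy-3-{(3E)-4-[(2R,4R,5S)-4-hydroxy-5-methyl-5-(4-methylpent-3-en-1-yl)oxolan-2-yl]pent-3-en-1-yl}-3,4-dimethyl-2-(prop-2-en-1-yl)cyclohexylidene]propan-1-ol | CC(C)=CCC[C@]1(C)O[C@@H](/C(C)=C/CC[C@@]2(C)[C@H](CC=C)/C(=C(/C)CO)CC[C@]2(C)O)C[C@H]1O | intermediate
35 | 34 with the allyl terminus carrying a 9-borabicyclo[3.3.1]nonan-9-yl group | CC(C)=CCC[C@]1(C)O[C@@H](/C(C)=C/CC[C@@]2(C)[C@H](CCCB3C4CCCC3CCC4)/C(=C(/C)CO)CC[C@]2(C)O)C[C@H]1O | intermediate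
36 | tetraol (target with CH2OH in place of CHO) | CC(C)=CCC[C@]1(C)O[C@@H](/C(C)=C/CC[C@@]2(C)[C@H](CCCO)/C(=C(/C)CO)CC[C@]2(C)O)C[C@H]1O | intermediate
37 | CNP0155390.1, (2Z)-2-[(2R,3S,4S)-4-hydroxy-3-{(3E)-4-[(2R,4R,5S)-4-hydroxy-5-methyl-5-(4-methylpent-3-en-1-yl)oxolan-2-yl]pent-3-en-1-yl}-2-(3-hydroxypropyl)-3,4-dimethylcyclohexylidene]propanal | CC(C)=CCC[C@]1(C)O[C@@H](/C(C)=C/CC[C@@]2(C)[C@H](CCCO)/C(=C(/C)C=O)CC[C@]2(C)O)C[C@H]1O | target

**Step count and risks**

Total: 21 steps. Longest linear sequence: 14 steps (steps 1–9, then 17–21); fragment B takes 7 steps (10–16).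

Step 7 (tandem methylenation/Claisen). The titanium carbene may methylenate the product lactone, the tertiary dienylic C–O bond may ionise on heating, and the transition state is a strained boat. Fallback from 9 back to 12: transacetalise diol 9 with (phenylselanyl)acetaldehyde diethyl acetal (PPTS, toluene, 4 Å sieves) to the 2-[(phenylselanyl)methyl]-1,3-dioxolane F1, oxidise it (NaIO4, NaHCO3, MeOH/H2O) to the selenoxide F2, and heat with DBU in xylene at 140 °C. Syn-elimination of benzeneselenenic acid gives the same ketene acetal 11, which rearranges to 12 with no carbene present.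

Step 8 (α-vinylation). Reductive elimination must build a quaternary carbon next to a tertiary one from a hindered enolate, and zerovalent palladium could ionise the allylic lactone. Fallback from 12 back to 13: Mukaiyama aldol addition of 12 to acetaldehyde (TiCl4, CH2Cl2, −78 °C) gives the β-hydroxy ketone F3, with the new bond again anti to the C5 branch. Martin sulfurane then dehydrates F3, which can only eliminate towards the methyl group, to give 13.

Step 9 (methyl addition). The α-quaternary ketone is hindered, the lactone competes, and the facial selectivity rests on a conformational argument. Fallback from 13 back to 14: saponify 13 (LiOH, THF/H2O) to the keto hydroxy acid F4, whose carboxylate is inert to the Grignard reagent, and add MeMgBr/CeCl3 in excess to reach the dihydroxy acid F5. Close the seven-membered lactone again through the primary allylic alcohol (2,4,6-trichlorobenzoyl chloride, Et3N, DMAP, Yamaguchi conditions) to give 14. This answers the chemoselectivity problem but not a wrong facial outcome.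

**Further compounds**

F1 | step 7 | (4R)-4-[4-(tert-butyldimethylsilyloxy)-3-methylcyclohexa-1,3-dien-1-yl]-4-methyl-2-[(phenylselanyl)methyl]-1,3-dioxolane (acetal epimers) | C[C@@]1(C2=CC(C)=C(O[Si](C)(C)C(C)(C)C)CC2)COC(C[Se]c3ccccc3)O1
F2 | step 7 | selenoxide of F1 | C[C@@]1(C2=CC(C)=C(O[Si](C)(C)C(C)(C)C)CC2)COC(C[Se](=O)c3ccccc3)O1
F3 | step 8 | (9R,9aR)-9-(1-hydroxyethyl)-5,9-dimethyl-4,6,7,9a-tetrahydro-3-benzoxepine-2,8(1H,9H)-dione (carbinol epimers) | CC(O)[C@@]1(C)[C@@H]2CC(=O)OCC(C)=C2CCC1=O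
F4 | step 9 | 2-[(1R,2S)-2-ethenyl-6-[(2Z)-1-hydroxypropan-2-ylidene]-2-methyl-3-oxocyclohexyl]acetic acid | C=C[C@@]1(C)[C@H](CC(=O)O)/C(=C(/C)CO)CCC1=O
F5 | step 9 | 2-[(1R,2S,3S)-2-ethenyl-3-hydroxy-6-[(2Z)-1-hydroxypropan-2-ylidene]-2,3-dimethylcyclohexyl]acetic acid | C=C[C@@]1(C)[C@H](CC(=O)O)/C(=C(/C)CO)CC[C@]1(C)O
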